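The lactone ring is traced back to an all-cis 2-methoxy-3,6-dihydro-2H-pyran, which is cut across O1–C2 and C5–C6 (lactone numbering) into a silyloxyacetaldehyde and a 1-methoxy-4-acyloxybutadiene. The key step, a catalytic asymmetric hetero-Diels–Alder reaction, exploits the fact that C5 (acyloxy) and C6 sit side by side and cis between ring oxygen O1 and the C3=C4 double bond. One cycloaddition closes the pyran ring, forms both bonds and sets C5 and C6 with the complete dienoate already in place. The precursor is the (1E,3E)-4-methoxybutadienyl ester of (2E,4E,6S)-4,6-dimethyldodeca-2,4-dienoic acid; its diene geometry is fixed beforehand by a stereoretentive copper-catalysed O-alkenylation.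

Key step: step 8

Assumption: the catalyst CrCl(L) (trivalent chromium; L = C27H29NO2, the O,N,O-dianion of (1R,2S)-1-{[3-(1-adamantyl)-2-hydroxy-5-methylbenzylidene]amino}indan-2-ol) is taken to deliver the diene to the Re face of 15, by analogy with 1-methoxybutadiene and the same aldehyde; if the sense proves opposite, the (1S,2R) antipode is used and nothing else changes.

Numbering: the names of 16 to 21 use pyran numbering (C2 carries the side chain, C3 the ester, C6 the acetal or lactone carbon); the overview uses lactone numbering.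

Design notes:
- The 1E,3E geometry of 14 is built in by steps 6 and 7, because γ-deprotonation of a 4-alkoxy-enal tends to place the alkoxy group cis and would give mainly the unreactive 3Z diene.
- The side-chain stereocentre comes from a bromo alcohol that cannot epimerise during chain extension.
- The acetal is oxidised only after the acrylate is in place, so the aldehyde of step 10 is never a 6-formyl lactone (prone to lose the C5 ester) and the silyl ether never meets chromic acid.

Step 1
Reactants: 1 (R)-3-bromo-2-methylpropan-1-ol; 2 pentylmagnesium bromide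
Product: 3 (S)-2-methyloctan-1-ol
Conditions: 2 (3 equiv), Li2CuCl4 (3 mol%), THF, −30 °C to rt; aq. NH4Cl
Reagents that add atoms: none
Why: Copper-catalysed sp3–sp3 cross-coupling of a Grignard reagent with a primary bromide (Kochi-type coupling) should proceed once the first equivalent of 2 has turned the hydroxyl group into its magnesium alkoxide; the stereocentre is not touched, and its descriptor changes from R to S only because the CIP ranking of the two CH2 arms is reversed.

Step 2
Reactants: 3 (S)-2-methyloctan-1-ol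
Product: 4 (S)-2-methyloctanal
Conditions: TEMPO (10 mol%), PhI(OAc)2 (1.1 equiv), CH2Cl2, rt
Reagents that add atoms: none
Why: Oxoammonium-mediated (TEMPO) oxidation of a primary alcohol stops at the aldehyde and needs no base, so the enolisable α-stereocentre should survive, and the crude aldehyde is used at once.

Step 3
Reactants: 4 (S)-2-methyloctanal; 5 2-(triphenylphosphoranylidene)propanal
Product: 6 (2E,4S)-2,4-dimethyldec-2-enal
Conditions: 5 (1.2 equiv), toluene, 90 °C
Reagents that add atoms: none
Why: Wittig olefination with a stabilised α-methyl formyl ylide should give the E trisubstituted enal under thermodynamic control, and the neutral medium leaves C4 untouched.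

Step 4
Reactants: 6 (2E,4S)-2,4-dimethyldec-2-enal; 7 ethyl (triphenylphosphoranylidene)acetate
Product: 8 ethyl (2E,4E,6S)-4,6-dimethyldodeca-2,4-dienoate
Conditions: 7 (1.3 equiv), CH2Cl2, rt to 40 °C
Reagents that add atoms: none
Why: E-selective Wittig olefination of an enal with a stabilised ester ylide should extend the chain to the 2E,4E dienoate without touching the existing alkene or C6.

Step 5
Reactants: 8 ethyl (2E,4E,6S)-4,6-dimethyldodeca-2,4-dienoate
Product: 9 (2E,4E,6S)-4,6-dimethyldodeca-2,4-dienoic acid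
Conditions: LiOH·H2O (3 equiv), THF/MeOH/H2O, rt; then 1 M HCl
Reagents that add atoms: lithium hydroxide, [Li+].[OH-]
Why: Saponification (acyl–oxygen cleavage by hydroxide) of the ethyl ester should give the acid, the conjugated diene and the remote C6 centre being inert to aqueous hydroxide at room temperature.

Step 6
Reactants: 10 (E)-3-methoxyprop-2-enal; 11 bis(4,4,5,5-tetramethyl-1,3,2-dioxaborolan-2-yl)methane
Product: 13 potassium trifluoro[(1E,3E)-4-methoxybuta-1,3-dien-1-yl]borate, via dienyl pinacol boronate 12 (not isolated)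
Conditions: 11 (1.2 equiv), LiTMP (1.2 equiv), THF, 0 °C; 10, −78 °C to rt; then KHF2 (aq.), MeOH, 0 °C, short contact
Reagents that add atoms: potassium hydrogen difluoride, [K+].[F-].F
Why: Boron–Wittig olefination (1,2-addition of the lithiated gem-diboronate to the aldehyde, then syn elimination of a boron–oxygen unit) should give the trans alkenylboronate while the E enol ether of 10 is carried through, and fluoride exchange then gives a trifluoroborate salt that can be purified by precipitation.

Step 7
Reactants: 9 (2E,4E,6S)-4,6-dimethyldodeca-2,4-dienoic acid; 13 potassium trifluoro[(1E,3E)-4-methoxybuta-1,3-dien-1-yl]borate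
Product: 14 (1E,3E)-4-methoxybuta-1,3-dien-1-yl (2E,4E,6S)-4,6-dimethyldodeca-2,4-dienoate
Conditions: 13 (2 equiv), CuBr (10 mol%), DMAP (20 mol%), 4 Å MS, O2 (1 atm), MeCN, 40 °C
Reagents that add atoms: none
Why: Copper-catalysed oxidative C–O coupling of a carboxylic acid with an alkenyltrifluoroborate (Chan–Lam–Evans type enol ester synthesis) proceeds by transmetalation and reductive elimination at copper with retention of alkene geometry, so the 1E,3E diene should be inherited from 13 instead of being left to an enolisation that would favour the Z enol ether.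

Step 8
Reactants: 14 (1E,3E)-4-methoxybuta-1,3-dien-1-yl (2E,4E,6S)-4,6-dimethyldodeca-2,4-dienoate; 15 (tert-butyldimethylsilyloxy)acetaldehyde
Product: 16 (2S,3S,6S)-2-{[(tert-butyldimethylsilyl)oxy]methyl}-6-methoxy-3,6-dihydro-2H-pyran-3-yl (2E,4E,6S)-4,6-dimethyldodeca-2,4-dienoate
Conditions: 15 (2 equiv), CrCl(L) (10 mol%), powdered 4 Å MS, TBME (2 M), rt, 48 h
Reagents that add atoms: none
Why: Proposed new method: the chromium Lewis acid (trivalent chromium) binds the carbonyl oxygen of 15 and the s-cis diene of 14 adds across C=O in a concerted, asynchronous [4+2] cycloaddition in which the C–C bond from the acyloxy-bearing diene terminus to the aldehyde carbon forms ahead of the O–C bond to the methoxy-bearing terminus; the closest known reaction type is the hetero-Diels–Alder reaction of 1-methoxybutadiene and of 4-alkyl-substituted 1-oxygenated dienes with silyloxyacetaldehydes under the same class of tridentate Schiff-base CrCl catalysts, whereas a 4-acyloxy-1-methoxy diene has not been used. The six-membered 3,6-dihydro-2H-pyran ring is closed by the cycloaddition itself, both ring bonds (C2–C3 and O1–C6, pyran numbering of 16) being made in the same event. C2 is set by the catalyst, which leaves only the Re face of the bound aldehyde open; C3 is set relative to C2 by the E geometry of the enol ester terminus together with the endo placement of the CH2OTBS group, which brings acyloxy and CH2OTBS cis; C6 follows likewise from the E enol ether and is erased in step 11. The step needs regioselectivity, secured by the methoxy group as the stronger donor, which makes the remote acyloxy-bearing carbon the nucleophilic end, and endo selectivity, which this catalyst class is known to enforce for aliphatic aldehydes. It also needs chemoselectivity, secured because the electron-poor, 4-methyl-substituted dienoate of the side chain cannot compete as a diene and the enol ester is not ionised by so mild a Lewis acid.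

Step 9
Reactants: 16 (2S,3S,6S)-2-{[(tert-butyldimethylsilyl)oxy]methyl}-6-methoxy-3,6-dihydro-2H-pyran-3-yl (2E,4E,6S)-4,6-dimethyldodeca-2,4-dienoate
Product: 17 (2S,3S,6S)-2-(hydroxymethyl)-6-methoxy-3,6-dihydro-2H-pyran-3-yl (2E,4E,6S)-4,6-dimethyldodeca-2,4-dienoate
Conditions: HF·pyridine, pyridine, THF, 0 °C to rt
Reagents that add atoms: none
Why: Fluoride-induced cleavage of the primary silyl ether under pyridine-buffered, non-basic conditions should free the alcohol without O-to-O acyl migration from C3 and without ionising the allylic acetal.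

Step 10
Reactants: 17 (2S,3S,6S)-2-(hydroxymethyl)-6-methoxy-3,6-dihydro-2H-pyran-3-yl (2E,4E,6S)-4,6-dimethyldodeca-2,4-dienoate; 18 tert-butyl (triphenylphosphoranylidene)acetate
Product: 20 tert-butyl (2E)-3-[(2S,3S,6S)-3-{[(2E,4E,6S)-4,6-dimethyldodeca-2,4-dienoyl]oxy}-6-methoxy-3,6-dihydro-2H-pyran-2-yl]prop-2-enoate, via aldehyde 19 (not isolated)
Conditions: Dess–Martin periodinane (1.3 equiv), 18 (2.5 equiv), CH2Cl2, 0 °C to rt
Reagents that add atoms: none
Why: Dess–Martin oxidation followed in the same flask by E-selective Wittig olefination with a stabilised ylide traps the α-alkoxy-β-acyloxy aldehyde as it forms under non-basic conditions, so that β-elimination of the dienoate and epimerisation at C2 should be avoided.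

Step 11
Reactants: 20 tert-butyl (2E)-3-[(2S,3S,6S)-3-{[(2E,4E,6S)-4,6-dimethyldodeca-2,4-dienoyl]oxy}-6-methoxy-3,6-dihydro-2H-pyran-2-yl]prop-2-enoate
Product: 21 tert-butyl (2E)-3-[(2S,3S)-3-{[(2E,4E,6S)-4,6-dimethyldodeca-2,4-dienoyl]oxy}-6-oxo-3,6-dihydro-2H-pyran-2-yl]prop-2-enoate
Conditions: CrO3, H2SO4, H2O/acetone (Jones reagent), 0 °C
Reagents that add atoms: water, O
Why: In this Jones oxidation of an allylic 2-alkoxy-dihydropyran acetal, acid ionises the methyl acetal, water adds to the oxocarbenium ion and chromic acid oxidises the resulting lactol to the α,β-unsaturated δ-lactone, the esters (tert-butyl included) being stable to brief exposure at 0 °C and C2 and C3 untouched.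

Step 12
Reactants: 21 tert-butyl (2E)-3-[(2S,3S)-3-{[(2E,4E,6S)-4,6-dimethyldodeca-2,4-dienoyl]oxy}-6-oxo-3,6-dihydro-2H-pyran-2-yl]prop-2-enoate
Product: 22 (2E)-3-[(2S,3S)-3-{[(2E,4E,6S)-4,6-dimethyldodeca-2,4-dienoyl]oxy}-6-oxo-3,6-dihydro-2H-pyran-2-yl]prop-2-enoic acid
Conditions: TFA/CH2Cl2 (1:4), 0 °C to rt
Reagents that add atoms: none
Why: Acid-catalysed alkyl–oxygen cleavage of the tert-butyl ester with loss of isobutene should free the acrylic acid, while the lactone, the allylic dienoate and both ring stereocentres are inert to anhydrous TFA.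

Compound list

1 | (R)-3-bromo-2-methylpropan-1-ol | BrC[C@H](C)CO | starting material
2 | pentylmagnesium bromide | CCCCC[Mg]Br | starting material
3 | (S)-2-methyloctan-1-ol | CCCCCC[C@H](C)CO | intermediate
4 | (S)-2-methyloctanal | CCCCCC[C@H](C)C=O | intermediate
5 | 2-(triphenylphosphoranylidene)propanal | CC(C=O)=P(c1ccccc1)(c1ccccc1)c1ccccc1 | starting material
6 | (2E,4S)-2,4-dimethyldec-2-enal | CCCCCC[C@H](C)/C=C(C)/C=O | intermediate
7 | ethyl (triphenylphosphoranylidene)acetate | CCOC(=O)C=P(c1ccccc1)(c1ccccc1)c1ccccc1 | starting material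
8 | ethyl (2E,4E,6S)-4,6-dimethyldodeca-2,4-dienoate | CCCCCC[C@H](C)/C=C(C)/C=C/C(=O)OCC | intermediate
9 | (2E,4E,6S)-4,6-dimethyldodeca-2,4-dienoic acid | CCCCCC[C@H](C)/C=C(C)/C=C/C(=O)O | intermediate
10 | (E)-3-methoxyprop-2-enal | CO/C=C/C=O | starting material
11 | bis(4,4,5,5-tetramethyl-1,3,2-dioxaborolan-2-yl)methane | CC1(C)OB(CB2OC(C)(C)C(C)(C)O2)OC1(C)C | starting material
12 | 2-[(1E,3E)-4-methoxybuta-1,3-dien-1-yl]-4,4,5,5-tetramethyl-1,3,2-dioxaborolane | CO/C=C/C=C/B1OC(C)(C)C(C)(C)O1 | intermediate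
13 | potassium trifluoro[(1E,3E)-4-methoxybuta-1,3-dien-1-yl]borate | CO/C=C/C=C/[B-](F)(F)F.[K+] | intermediate
14 | (1E,3E)-4-methoxybuta-1,3-dien-1-yl (2E,4E,6S)-4,6-dimethyldodeca-2,4-dienoate | CCCCCC[C@H](C)/C=C(C)/C=C/C(=O)O/C=C/C=C/OC | intermediate
15 | (tert-butyldimethylsilyloxy)acetaldehyde | O=CCO[Si](C)(C)C(C)(C)C | starting material
16 | (2S,3S,6S)-2-{[(tert-butyldimethylsilyl)oxy]methyl}-6-methoxy-3,6-dihydro-2H-pyran-3-yl (2E,4E,6S)-4,6-dimethyldodeca-2,4-dienoate | CCCCCC[C@H](C)/C=C(C)/C=C/C(=O)O[C@H]1C=C[C@@H](OC)O[C@H]1CO[Si](C)(C)C(C)(C)C | intermediate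
17 | (2S,3S,6S)-2-(hydroxymethyl)-6-methoxy-3,6-dihydro-2H-pyran-3-yl (2E,4E,6S)-4,6-dimethyldodeca-2,4-dienoate | CCCCCC[C@H](C)/C=C(C)/C=C/C(=O)O[C@H]1C=C[C@@H](OC)O[C@H]1CO | intermediate
18 | tert-butyl (triphenylphosphoranylidene)acetate | CC(C)(C)OC(=O)C=P(c1ccccc1)(c1ccccc1)c1ccccc1 | starting material
19 | (2R,3S,6S)-2-formyl-6-methoxy-3,6-dihydro-2H-pyran-3-yl (2E,4E,6S)-4,6-dimethyldodeca-2,4-dienoate | CCCCCC[C@H](C)/C=C(C)/C=C/C(=O)O[C@H]1C=C[C@@H](OC)O[C@H]1C=O | intermediate
20 | tert-butyl (2E)-3-[(2S,3S,6S)-3-{[(2E,4E,6S)-4,6-dimethyldodeca-2,4-dienoyl]oxy}-6-methoxy-3,6-dihydro-2H-pyran-2-yl]prop-2-enoate | CCCCCC[C@H](C)/C=C(C)/C=C/C(=O)O[C@H]1C=C[C@@H](OC)O[C@H]1/C=C/C(=O)OC(C)(C)C | intermediate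
21 | tert-butyl (2E)-3-[(2S,3S)-3-{[(2E,4E,6S)-4,6-dimethyldodeca-2,4-dienoyl]oxy}-6-oxo-3,6-dihydro-2H-pyran-2-yl]prop-2-enoate | CCCCCC[C@H](C)/C=C(C)/C=C/C(=O)O[C@H]1C=CC(=O)O[C@H]1/C=C/C(=O)OC(C)(C)C | intermediate
22 | (2E)-3-[(2S,3S)-3-{[(2E,4E,6S)-4,6-dimethyldodeca-2,4-dienoyl]oxy}-6-oxo-3,6-dihydro-2H-pyran-2-yl]prop-2-enoic acid | CCCCCC[C@H](C)/C=C(C)/C=C/C(=O)O[C@H]1C=CC(=O)O[C@H]1/C=C/C(=O)O | target

Total step count: 12. Longest linear sequence: 11 steps (1 to 5, then 7 to 12); step 6 is a one-step branch.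

Steps most likely to fail

Step 8 (hetero-Diels–Alder). The diene may be too weakly nucleophilic once its reacting terminus carries an acyloxy group, so that cycloaddition stalls while the Lewis acid slowly degrades the enol ester or enol ether; facial and endo control may also erode if forcing conditions are needed. The fallback uses known furan oxidation chemistry, sets out from 15 and 9 and comes back at 21.
- 15 is treated with 2-furyllithium (furan, n-BuLi, THF, −78 °C) to give racemic 2-[(tert-butyldimethylsilyl)oxy]-1-(furan-2-yl)ethan-1-ol F1.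
- Sharpless kinetic resolution (Ti(OiPr)4, L-(+)-diisopropyl tartrate, tBuOOH, CH2Cl2, −20 °C) should oxidise the S enantiomer selectively in an Achmatowicz rearrangement to (2S)-2-{[(tert-butyldimethylsilyl)oxy]methyl}-6-hydroxy-2H-pyran-3(6H)-one F2.
- O-Methylation (MeI, Ag2O) should give mainly the 2,6-trans acetal (2S,6R)-2-{[(tert-butyldimethylsilyl)oxy]methyl}-6-methoxy-2H-pyran-3(6H)-one F3.
- Luche reduction (NaBH4, CeCl3, MeOH, −78 °C) should give the 2,3-trans allylic alcohol (2S,3R,6R)-2-{[(tert-butyldimethylsilyl)oxy]methyl}-6-methoxy-3,6-dihydro-2H-pyran-3-ol F4.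
- Mitsunobu esterification with 9 (PPh3, DIAD, THF) inverts C3 and should give the 6-epimer of 16 F5.
- F5 is carried through the conditions of steps 9 to 11: the 6-epimer of 17 F6, the 6-epimer of 19 F7 (not isolated) and the 6-epimer of 20 F8. The Jones oxidation removes the acetal centre, so F8 gives 21.

Step 7 (copper-catalysed O-alkenylation). Protodeboronation or oxidative homocoupling of the electron-rich dienylborate may outrun C–O bond formation. The fallback sets out from 9, comes back at 14 and also makes step 6 unnecessary.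
- 9 is converted with oxalyl chloride and catalytic DMF in CH2Cl2 into (2E,4E,6S)-4,6-dimethyldodeca-2,4-dienoyl chloride F9.
- Cross-metathesis of allyl methyl ether with crotonaldehyde (second-generation Grubbs catalyst, CH2Cl2, 40 °C) gives (E)-4-methoxybut-2-enal F10.
- F10 is deprotonated at C4 with KOtBu in THF at −78 °C to potassium (1E)-4-methoxybuta-1,3-dien-1-olate F11 (not isolated), which is O-acylated by F9 to give 14.
- This classical enol ester synthesis fixes the 1E geometry through the s-trans enal but not the enol ether geometry. The (1E,3Z) isomer of 14 F12 is expected as a co-product and is removed by chromatography or left unreacted in step 8, since it cannot adopt the s-cis conformation.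

Step 11 (acetal to lactone). The strongly acidic chromic acid medium may cleave the tert-butyl ester or attack the trisubstituted alkene of the dienoate before the acetal is oxidised. The fallback separates ionisation from oxidation, sets out from 20 and comes back at 21.
- The acetal is hydrolysed under mild acid (PPTS, acetone/H2O, rt) to tert-butyl (2E)-3-[(2S,3S)-3-{[(2E,4E,6S)-4,6-dimethyldodeca-2,4-dienoyl]oxy}-6-hydroxy-3,6-dihydro-2H-pyran-2-yl]prop-2-enoate F13, an anomeric mixture.
- The allylic lactol is then oxidised under neutral conditions with MnO2 in CH2Cl2 to 21.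

Further compounds

F1 | step 8 | rac-2-[(tert-butyldimethylsilyl)oxy]-1-(furan-2-yl)ethan-1-ol | OC(CO[Si](C)(C)C(C)(C)C)c1ccco1
F2 | step 8 | (2S)-2-{[(tert-butyldimethylsilyl)oxy]methyl}-6-hydroxy-2H-pyran-3(6H)-one (both anomers) | O=C1C=CC(O)O[C@H]1CO[Si](C)(C)C(C)(C)C
F3 | step 8 | (2S,6R)-2-{[(tert-butyldimethylsilyl)oxy]methyl}-6-methoxy-2H-pyran-3(6H)-one | O=C1C=C[C@H](OC)O[C@H]1CO[Si](C)(C)C(C)(C)C
F4 | step 8 | (2S,3R,6R)-2-{[(tert-butyldimethylsilyl)oxy]methyl}-6-methoxy-3,6-dihydro-2H-pyran-3-ol | O[C@@H]1C=C[C@H](OC)O[C@H]1CO[Si](C)(C)C(C)(C)C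
F5 | step 8 | (2S,3S,6R)-2-{[(tert-butyldimethylsilyl)oxy]methyl}-6-methoxy-3,6-dihydro-2H-pyran-3-yl (2E,4E,6S)-4,6-dimethyldodeca-2,4-dienoate | CCCCCC[C@H](C)/C=C(C)/C=C/C(=O)O[C@H]1C=C[C@H](OC)O[C@H]1CO[Si](C)(C)C(C)(C)C
F6 | step 8 | (2S,3S,6R)-2-(hydroxymethyl)-6-methoxy-3,6-dihydro-2H-pyran-3-yl (2E,4E,6S)-4,6-dimethyldodeca-2,4-dienoate | CCCCCC[C@H](C)/C=C(C)/C=C/C(=O)O[C@H]1C=C[C@H](OC)O[C@H]1CO
F7 | step 8 | (2R,3S,6R)-2-formyl-6-methoxy-3,6-dihydro-2H-pyran-3-yl (2E,4E,6S)-4,6-dimethyldodeca-2,4-dienoate | CCCCCC[C@H](C)/C=C(C)/C=C/C(=O)O[C@H]1C=C[C@H](OC)O[C@H]1C=O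
F8 | step 8 | tert-butyl (2E)-3-[(2S,3S,6R)-3-{[(2E,4E,6S)-4,6-dimethyldodeca-2,4-dienoyl]oxy}-6-methoxy-3,6-dihydro-2H-pyran-2-yl]prop-2-enoate | CCCCCC[C@H](C)/C=C(C)/C=C/C(=O)O[C@H]1C=C[C@H](OC)O[C@H]1/C=C/C(=O)OC(C)(C)C
F9 | step 7 | (2E,4E,6S)-4,6-dimethyldodeca-2,4-dienoyl chloride | CCCCCC[C@H](C)/C=C(C)/C=C/C(=O)Cl
F10 | step 7 | (E)-4-methoxybut-2-enal | COC/C=C/C=O
F11 | step 7 | potassium (1E)-4-methoxybuta-1,3-dien-1-olate (enol ether geometry mixed) | COC=C/C=C/[O-].[K+]
F12 | step 7 | (1E,3Z)-4-methoxybuta-1,3-dien-1-yl (2E,4E,6S)-4,6-dimethyldodeca-2,4-dienoate | CCCCCC[C@H](C)/C=C(C)/C=C/C(=O)O/C=C/C=C\OC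
F13 | step 11 | tert-butyl (2E)-3-[(2S,3S)-3-{[(2E,4E,6S)-4,6-dimethyldodeca-2,4-dienoyl]oxy}-6-hydroxy-3,6-dihydro-2H-pyran-2-yl]prop-2-enoate (both anomers) | CCCCCC[C@H](C)/C=C(C)/C=C/C(=O)O[C@H]1C=CC(O)O[C@H]1/C=C/C(=O)OC(C)(C)C
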